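**Retrosynthetic overview**
1. The last disconnection is the 4'-O-benzyl ether, removed by hydrogenolysis. The six methyl ethers are carried through untouched.
2. Ring C (the 4-pyranone) is the only ring formed. Its O1–C2 bond comes from iodine-catalysed oxidative cyclisation of a 2'-hydroxychalcone.
3. The chalcone C=C bond comes from a Claisen–Schmidt condensation of the ring A acetophenone and the ring B aldehyde.
4. The ring A ketone comes from 3,4,5-trimethoxyphenol by C-acetylation, bromination of the last free ring C–H, and copper-catalysed exchange of Br for OMe.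
5. The ring B aldehyde is O-benzylsyringaldehyde. Rings A and B are bought as arenes and ring C is closed last.

Assumption: the target has no stereocentre, axis or plane of chirality, so it is achiral and no enantioselective step is needed. The only stereochemical feature on the way is the E alkene of the chalcone.

**Step 1**
Reactants: 1 3,4,5-trimethoxyphenol
Product: 2 1-(6-hydroxy-2,3,4-trimethoxyphenyl)ethanone
Conditions: AcOH (3 equiv), BF3·OEt2 (solvent), 85 °C, 3 h; ice–water
Reagents that add atoms: acetic acid, CC(=O)O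
Why: Friedel–Crafts C-acylation (Fries-type) puts BF3-activated acetic acid on one of the two symmetry-equivalent positions ortho to OH, and the hydrogen-bonded o-hydroxyketone formed resists a second acylation; no stereocentre is made.

**Step 2**
Reactants: 2 1-(6-hydroxy-2,3,4-trimethoxyphenyl)ethanone
Product: 3 1-(3-bromo-2-hydroxy-4,5,6-trimethoxyphenyl)ethanone
Conditions: NBS (1.05 equiv), MeCN, 0 °C to rt, dark
Reagents that add atoms: N-bromosuccinimide, O=C1CCC(=O)N1Br
Why: Electrophilic aromatic bromination takes the only ring C–H left, which is ortho to OH, ortho to one OMe, para to another and meta to the acetyl group, so it outruns enol bromination of the chelated ketone.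

**Step 3**
Reactants: 3 1-(3-bromo-2-hydroxy-4,5,6-trimethoxyphenyl)ethanone
Product: 4 1-(2-hydroxy-3,4,5,6-tetramethoxyphenyl)ethanone
Conditions: NaOMe (6 equiv), CuBr (0.2 equiv), MeOH–DMF, 110 °C, N2; then dilute aq. HCl
Reagents that add atoms: sodium methoxide, C[O-].[Na+]
Why: Ullmann-type methoxylation with monovalent copper (the reaction type that turns 5-bromovanillin into syringaldehyde) exchanges an aryl bromide ortho to a phenoxide for OMe, and the phenoxide form lowers the electrophilicity of the hindered ketone and slows its self-condensation.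

**Step 4**
Reactants: 5 syringaldehyde (4-hydroxy-3,5-dimethoxybenzaldehyde)
Product: 6 4-(benzyloxy)-3,5-dimethoxybenzaldehyde
Conditions: BnBr (1.1 equiv), K2CO3 (1.5 equiv), DMF, 60 °C
Reagents that add atoms: benzyl bromide, BrCc1ccccc1
Why: Williamson ether synthesis (SN2 of the acidic para-formyl phenoxide on benzyl bromide) masks the phenol, which as its anion would deactivate the aldehyde in the next step.

**Step 5**
Reactants: 4 1-(2-hydroxy-3,4,5,6-tetramethoxyphenyl)ethanone; 6 4-(benzyloxy)-3,5-dimethoxybenzaldehyde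
Product: 8 (E)-4-(benzyloxy)-2'-hydroxy-3,3',4',5,5',6'-hexamethoxychalcone, via aldol adduct 7 (not isolated)
Conditions: KOH (10 equiv), EtOH–H2O, rt, 24–48 h; then dilute aq. HCl
Reagents that add atoms: none
Why: In this Claisen–Schmidt (crossed aldol) condensation only 4 can enolise and only 6 carries an aldehyde, and E1cB loss of water from 7 erases its racemic carbinol centre and gives the conjugated E enone as the thermodynamic product.

**Step 6**
Reactants: 8 (E)-4-(benzyloxy)-2'-hydroxy-3,3',4',5,5',6'-hexamethoxychalcone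
Product: 11 4'-(benzyloxy)-3',5,5',6,7,8-hexamethoxyflavone, via flavanone 9 (not isolated), via 3-iodoflavanone 10 (not isolated)
Conditions: I2 (0.1 equiv), DMSO, 120 °C, 3 h
Reagents that add atoms: none
Why: In this iodine-catalysed oxidative cyclisation of a 2'-hydroxychalcone, oxa-Michael closure forms ring C, α-iodination and loss of HI give the aromatic 4-pyranone, DMSO re-oxidises HI to I2, and the transient stereocentres vanish in the planar product.

**Step 7**
Reactants: 11 4'-(benzyloxy)-3',5,5',6,7,8-hexamethoxyflavone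
Product: 12 4'-hydroxy-3',5,5',6,7,8-hexamethoxyflavone
Conditions: H2 (1 atm), 10% Pd/C, EtOAc–MeOH, rt, stopped at full conversion
Reagents that add atoms: none
Why: Catalytic hydrogenolysis of the benzylic C–O bond is much faster at 1 atm and room temperature than reduction of the vinylogous-ester C2=C3 bond of a flavone, and the methyl ethers are inert, so only the 4'-OH is unmasked.

**Compound list**
1 | 3,4,5-trimethoxyphenol | COc1cc(O)cc(OC)c1OC | starting material
2 | 1-(6-hydroxy-2,3,4-trimethoxyphenyl)ethanone | CC(=O)c1c(O)cc(OC)c(OC)c1OC | intermediate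
3 | 1-(3-bromo-2-hydroxy-4,5,6-trimethoxyphenyl)ethanone | CC(=O)c1c(O)c(Br)c(OC)c(OC)c1OC | intermediate
4 | 1-(2-hydroxy-3,4,5,6-tetramethoxyphenyl)ethanone | CC(=O)c1c(O)c(OC)c(OC)c(OC)c1OC | intermediate
5 | syringaldehyde (4-hydroxy-3,5-dimethoxybenzaldehyde) | COc1cc(C=O)cc(OC)c1O | starting material
6 | 4-(benzyloxy)-3,5-dimethoxybenzaldehyde | COc1cc(C=O)cc(OC)c1OCc1ccccc1 | intermediate
7 | aldol adduct, racemic 3-[4-(benzyloxy)-3,5-dimethoxyphenyl]-3-hydroxy-1-(2-hydroxy-3,4,5,6-tetramethoxyphenyl)propan-1-one, not isolated | COc1cc(C(O)CC(=O)c2c(O)c(OC)c(OC)c(OC)c2OC)cc(OC)c1OCc1ccccc1 | intermediate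
8 | (E)-4-(benzyloxy)-2'-hydroxy-3,3',4',5,5',6'-hexamethoxychalcone | COc1cc(/C=C/C(=O)c2c(O)c(OC)c(OC)c(OC)c2OC)cc(OC)c1OCc1ccccc1 | intermediate
9 | racemic 4'-(benzyloxy)-3',5,5',6,7,8-hexamethoxyflavanone, not isolated | COc1cc(C2CC(=O)c3c(OC)c(OC)c(OC)c(OC)c3O2)cc(OC)c1OCc1ccccc1 | intermediate
10 | racemic 4'-(benzyloxy)-3-iodo-3',5,5',6,7,8-hexamethoxyflavanone (diastereomer mixture), not isolated | COc1cc(C2Oc3c(OC)c(OC)c(OC)c(OC)c3C(=O)C2I)cc(OC)c1OCc1ccccc1 | intermediate
11 | 4'-(benzyloxy)-3',5,5',6,7,8-hexamethoxyflavone | COc1cc(-c2cc(=O)c3c(OC)c(OC)c(OC)c(OC)c3o2)cc(OC)c1OCc1ccccc1 | intermediate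
12 | 4'-hydroxy-3',5,5',6,7,8-hexamethoxyflavone (achiral) | COc1cc(-c2cc(=O)c3c(OC)c(OC)c(OC)c(OC)c3o2)cc(OC)c1O | target

**Total step count:** 7.
**Longest linear sequence:** 6 (steps 1, 2, 3, 5, 6 and 7). Step 4 is a one-step side branch.

**Three steps most likely to fail**

**Risk one, step 3.** Copper-catalysed methoxylation of a fully substituted, enolisable bromoketone can stall. It can also lose bromine reductively to return 2, or give aldol tars in hot methoxide.

The fallback builds the C–O bond by formylation and Dakin oxidation instead of by coupling. It sets out from 2 and comes back at 4.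
- Duff formylation of 2 (hexamethylenetetramine, CF3CO2H, 80 °C, then aq. HCl) puts the aldehyde on the only free ring carbon. This gives 3-acetyl-2-hydroxy-4,5,6-trimethoxybenzaldehyde F1.
- Dakin oxidation (1.05 equiv H2O2, aq. NaOH, 0 °C) is far faster for the aldehyde than for the hindered methyl ketone. It gives 1-(2,3-dihydroxy-4,5,6-trimethoxyphenyl)ethanone F2.
- One equivalent of MeI with K2CO3 in acetone methylates the free 3-OH. The 2-OH is held in a hydrogen bond to the ketone and stays free, which gives 4.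

**Risk two, step 6.** The HI formed at 120 °C can cleave the peri 5-OMe. The reaction can also stop at flavanone 9, or iodine can attack the electron-rich rings.

The fallback closes ring C without any oxidant, by the Baker–Venkataraman route. It sets out from 6, uses 4 as the partner, and comes back at 11.
- Pinnick oxidation of 6 (NaClO2, NaH2PO4, 2-methyl-2-butene, t-BuOH–H2O) gives 4-(benzyloxy)-3,5-dimethoxybenzoic acid F3.
- Steglich esterification of F3 and phenol 4 (EDC·HCl, DMAP, CH2Cl2) gives 2-acetyl-3,4,5,6-tetramethoxyphenyl 4-(benzyloxy)-3,5-dimethoxybenzoate F4.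
- KOH in pyridine at 50 °C moves the aroyl group from oxygen to the acetyl carbon. This gives 1-[4-(benzyloxy)-3,5-dimethoxyphenyl]-3-(2-hydroxy-3,4,5,6-tetramethoxyphenyl)propane-1,3-dione F5.
- Catalytic p-TsOH·H2O in refluxing toluene cyclodehydrates F5 to 11.

**Risk three, step 7.** Traces of sulfur or iodide carried over from step 6 can poison the palladium. Forcing the reaction then risks reducing the C2=C3 bond or the carbonyl group.

The fallback removes the reductive step by using an acid-labile protecting group from the start. It sets out from 5, uses 4 as the partner, and comes back at 12.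
- Chloromethyl methyl ether and i-Pr2NEt in CH2Cl2 convert 5 into 3,5-dimethoxy-4-(methoxymethoxy)benzaldehyde F6.
- KOH in EtOH condenses F6 and 4 to (E)-2'-hydroxy-3,3',4',5,5',6'-hexamethoxy-4-(methoxymethoxy)chalcone F7.
- I2 in DMSO at 120 °C gives 3',5,5',6,7,8-hexamethoxy-4'-(methoxymethoxy)flavone F8. Any acetal loss at this stage only shortens the path.
- Brief treatment of F8 with dilute HCl in MeOH at 40 °C gives 12 and leaves the 5-OMe intact.

**Further compounds**
F1 | step 3 | 3-acetyl-2-hydroxy-4,5,6-trimethoxybenzaldehyde | CC(=O)c1c(O)c(C=O)c(OC)c(OC)c1OC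
F2 | step 3 | 1-(2,3-dihydroxy-4,5,6-trimethoxyphenyl)ethanone | CC(=O)c1c(O)c(O)c(OC)c(OC)c1OC
F3 | step 6 | 4-(benzyloxy)-3,5-dimethoxybenzoic acid | COc1cc(C(=O)O)cc(OC)c1OCc1ccccc1
F4 | step 6 | 2-acetyl-3,4,5,6-tetramethoxyphenyl 4-(benzyloxy)-3,5-dimethoxybenzoate | CC(=O)c1c(OC(=O)c2cc(OC)c(OCc3ccccc3)c(OC)c2)c(OC)c(OC)c(OC)c1OC
F5 | step 6 | 1-[4-(benzyloxy)-3,5-dimethoxyphenyl]-3-(2-hydroxy-3,4,5,6-tetramethoxyphenyl)propane-1,3-dione | COc1cc(C(=O)CC(=O)c2c(O)c(OC)c(OC)c(OC)c2OC)cc(OC)c1OCc1ccccc1
F6 | step 7 | 3,5-dimethoxy-4-(methoxymethoxy)benzaldehyde | COCOc1c(OC)cc(C=O)cc1OC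
F7 | step 7 | (E)-2'-hydroxy-3,3',4',5,5',6'-hexamethoxy-4-(methoxymethoxy)chalcone | COCOc1c(OC)cc(/C=C/C(=O)c2c(O)c(OC)c(OC)c(OC)c2OC)cc1OC
F8 | step 7 | 3',5,5',6,7,8-hexamethoxy-4'-(methoxymethoxy)flavone | COCOc1c(OC)cc(-c2cc(=O)c3c(OC)c(OC)c(OC)c(OC)c3o2)cc1OC
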